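Everything rests on disconnecting, in each terminal ring C, the bond from the ring carbon to the chain carbonyl C1 together with one adjacent ring C–O bond. Ring C carries an oxygen, the acyl carbon C1 and a second oxygen on three consecutive ring carbons, and 3-methoxybenzyne supplies this 1,2,3-array when it inserts into the C1–OH bond of a carboxylic acid. One operation therefore converts both carboxyl groups of a biaryl diacid into 2-hydroxy-6-methoxyphenyl ketones, forming two aryl–C1 and two aryl–O bonds. The precursor is a tetramethoxybiphenyl bearing two 8-carboxyoctyl chains, built by Suzuki coupling, double Wittig olefination and hydrogenation; BBr3 finally frees all eight phenols.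

Key step: step 6

Remark: the target has no stereocentre and its biaryl axis carries only two ortho substituents, so it is treated as freely rotating; the alkenes of 8 are drawn without geometry because both isomers converge in step 5.

Step 1
Reactants: 1 3-bromo-4,5-dimethoxybenzaldehyde
Product: 2 3,4-dimethoxy-5-(4,4,5,5-tetramethyl-1,3,2-dioxaborolan-2-yl)benzaldehyde
Conditions: B2pin2 (1.2 equiv), Pd(dppf)Cl2 (3 mol %), KOAc (3 equiv), 1,4-dioxane, 90 °C
Reagents that add atoms: bis(pinacolato)diboron, CC1(C)OB(OC1(C)C)B1OC(C)(C)C(C)(C)O1
Why: Miyaura borylation, in which zerovalent palladium inserts into the aryl–Br bond and the acetate-ligated arylpalladium transmetalates with the diboron reagent, while the weak base KOAc leaves the aldehyde untouched and suppresses onward biaryl coupling.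

Step 2
Reactants: 2 3,4-dimethoxy-5-(4,4,5,5-tetramethyl-1,3,2-dioxaborolan-2-yl)benzaldehyde; 3 2-bromo-4,5-dimethoxybenzaldehyde
Product: 4 2',3',4,5-tetramethoxybiphenyl-2,5'-dicarbaldehyde
Conditions: Pd(dppf)Cl2 (5 mol %), K2CO3 (3 equiv), 1,4-dioxane/H2O (4:1), 90 °C
Reagents that add atoms: none
Why: Suzuki–Miyaura coupling, in which the bromide ortho to the formyl group is activated for oxidative addition and boron sits on the ring where it is not ortho to a formyl group, so protodeboronation should be slow and both aldehydes should survive aqueous carbonate.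

Step 3
Reactants: 5 8-bromooctanoic acid
Product: 6 (7-carboxyheptyl)triphenylphosphonium bromide
Conditions: PPh3 (1.05 equiv), MeCN, reflux
Reagents that add atoms: triphenylphosphine, c1ccc(cc1)P(c1ccccc1)c1ccccc1
Why: SN2 quaternization of triphenylphosphine by the unhindered primary bromide, which tolerates the free carboxylic acid and should give a crystalline salt.

Step 4
Reactants: 4 2',3',4,5-tetramethoxybiphenyl-2,5'-dicarbaldehyde; 6 (7-carboxyheptyl)triphenylphosphonium bromide (2.6 equiv)
Product: 8 9,9'-(2',3',4,5-tetramethoxybiphenyl-2,5'-diyl)di(non-8-enoic acid) as a Z/E mixture at both alkenes, via carboxylate ylide 7 (not isolated)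
Conditions: 6, KOtBu (5.4 equiv), THF, 0 °C to rt; then 4, 0 °C to rt; aq. HCl work-up
Reagents that add atoms: none
Why: Wittig olefination, in which two equivalents of base per salt give the carboxylate ylide, a non-stabilized ylide that should add readily to both non-enolizable aryl aldehydes, and the alkene geometry (mainly Z expected) is irrelevant because step 5 saturates both double bonds.

Step 5
Reactants: 8 9,9'-(2',3',4,5-tetramethoxybiphenyl-2,5'-diyl)di(non-8-enoic acid)
Product: 9 9,9'-(2',3',4,5-tetramethoxybiphenyl-2,5'-diyl)dinonanoic acid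
Conditions: H2 (1 atm), 10% Pd/C, EtOAc/MeOH, rt
Reagents that add atoms: none
Why: Heterogeneous catalytic hydrogenation should saturate the two styrene-type double bonds and leave the aryl methyl ethers, the carboxylic acids and the biaryl untouched, since no benzylic heteroatom or halide is present.

Step 6
Reactants: 9 9,9'-(2',3',4,5-tetramethoxybiphenyl-2,5'-diyl)dinonanoic acid; 10 3-methoxy-2-(trimethylsilyl)phenyl trifluoromethanesulfonate (3 equiv)
Product: 12 9,9'-(2',3',4,5-tetramethoxybiphenyl-2,5'-diyl)bis[1-(2-hydroxy-6-methoxyphenyl)nonan-1-one], via 3-methoxybenzyne 11 (not isolated)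
Conditions: CsF (8 equiv), dry THF, 125 °C, sealed tube; aq. NH4Cl work-up
Reagents that add atoms: none
Why: Fluoride attacks silicon in 10 and triflate leaves to give aryne 11; a carboxylate oxygen of 9 adds to the aryne carbon meta to the methoxy group, the aryl anion formed beside the methoxy group attacks the neighbouring ester carbonyl, and the strained four-membered alkoxide opens to the cesium phenoxide of the ortho-acylphenol, a net insertion into the C1–O bond that occurs once at each chain end. The closest known reaction type is the C–O insertion of arynes from ortho-silylaryl triflates into carboxylic acids, which gives ortho-hydroxyaryl ketones with CsF in hot THF. No ring is closed and no stereocentre is created. Two selectivities are needed: the orientation of addition, secured by the methoxy group, whose inductive pull and the resulting aryne distortion send the nucleophile to the distal carbon and so place the acyl group between the two oxygens, and acyl transfer ahead of protonation of the aryl anion, which would stop at the aryl ester and is disfavoured by the high temperature, the aprotic solvent and the excess of CsF. The product phenoxide is chelated to the new ketone and is a poor nucleophile, which should limit further arylation, and the tetramethoxybiphenyl core and the saturated chains offer no competing acidic or nucleophilic site.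

Step 7
Reactants: 12 9,9'-(2',3',4,5-tetramethoxybiphenyl-2,5'-diyl)bis[1-(2-hydroxy-6-methoxyphenyl)nonan-1-one]
Product: 13 9,9'-(2',3',4,5-tetrahydroxybiphenyl-2,5'-diyl)bis[1-(2,6-dihydroxyphenyl)nonan-1-one]
Conditions: BBr3 (12 equiv), CH2Cl2, −78 °C to rt, argon; then ice-water
Reagents that add atoms: none
Why: Lewis-acid ether cleavage, in which BBr3 coordinates to each ether oxygen and bromide removes the methyl group by SN2, the two ethers ortho to the ketones being helped by chelation, while the aryl ketones and alkyl chains are inert and hydrolysis of the aryl borates should release the octaphenol.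

Compound list
1 | 3-bromo-4,5-dimethoxybenzaldehyde | COc1cc(C=O)cc(Br)c1OC | starting material
2 | 3,4-dimethoxy-5-(4,4,5,5-tetramethyl-1,3,2-dioxaborolan-2-yl)benzaldehyde | COc1cc(C=O)cc(B2OC(C)(C)C(C)(C)O2)c1OC | intermediate
3 | 2-bromo-4,5-dimethoxybenzaldehyde | COc1cc(Br)c(C=O)cc1OC | starting material
4 | 2',3',4,5-tetramethoxybiphenyl-2,5'-dicarbaldehyde | COc1cc(C=O)cc(-c2cc(OC)c(OC)cc2C=O)c1OC | intermediate
5 | 8-bromooctanoic acid | OC(=O)CCCCCCCBr | starting material
6 | (7-carboxyheptyl)triphenylphosphonium bromide | OC(=O)CCCCCCC[P+](c1ccccc1)(c1ccccc1)c1ccccc1.[Br-] | intermediate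
7 | potassium 8-(triphenyl-λ5-phosphanylidene)octanoate (carboxylate ylide, formed in the flask) | [K+].[O-]C(=O)CCCCCCC=P(c1ccccc1)(c1ccccc1)c1ccccc1 | intermediate
8 | 9,9'-(2',3',4,5-tetramethoxybiphenyl-2,5'-diyl)di(non-8-enoic acid), Z/E mixture at both alkenes | OC(=O)CCCCCCC=Cc1cc(OC)c(OC)c(-c2cc(OC)c(OC)cc2C=CCCCCCCC(=O)O)c1 | intermediate
9 | 9,9'-(2',3',4,5-tetramethoxybiphenyl-2,5'-diyl)dinonanoic acid | OC(=O)CCCCCCCCc1cc(OC)c(OC)c(-c2cc(OC)c(OC)cc2CCCCCCCCC(=O)O)c1 | intermediate
10 | 3-methoxy-2-(trimethylsilyl)phenyl trifluoromethanesulfonate | COc1cccc(OS(=O)(=O)C(F)(F)F)c1[Si](C)(C)C | starting material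
11 | 3-methoxybenzyne (1-methoxycyclohexa-1,3-dien-5-yne, formed in the flask) | COC1=CC=CC#C1 | intermediate
12 | 9,9'-(2',3',4,5-tetramethoxybiphenyl-2,5'-diyl)bis[1-(2-hydroxy-6-methoxyphenyl)nonan-1-one] | O=C(CCCCCCCCc1cc(OC)c(OC)c(-c2cc(OC)c(OC)cc2CCCCCCCCC(=O)c2c(O)cccc2OC)c1)c1c(O)cccc1OC | intermediate
13 | 9,9'-(2',3',4,5-tetrahydroxybiphenyl-2,5'-diyl)bis[1-(2,6-dihydroxyphenyl)nonan-1-one] | O=C(CCCCCCCCc1cc(O)c(O)c(-c2cc(O)c(O)cc2CCCCCCCCC(=O)c2c(O)cccc2O)c1)c1c(O)cccc1O | target

Total step count: 7. Longest linear sequence: 6 steps (steps 1, 2, 4, 5, 6 and 7; step 3 is a one-step branch).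

Steps most likely to fail

Step 6. Protonation of the aryl anion may outrun acyl transfer and stop at aryl esters, only one of the two carboxyl groups may be converted, or surplus aryne may arylate the product phenoxide. The fallback sets out from 9 and makes the aryl–C1 bonds by acyl substitution. Diacid 9 would be activated with 1,1'-carbonyldiimidazole and treated with N,O-dimethylhydroxylamine hydrochloride to give bis(Weinreb amide) F1. 2,6-Dimethoxyphenyllithium F2 would be generated from 1,3-dimethoxybenzene and n-BuLi in THF by lithiation between the two methoxy groups. Its addition to F1 would give, after collapse of the chelated tetrahedral intermediates on aqueous NH4Cl work-up, octamethyl ether diketone F3. BBr3 in CH2Cl2 would then cleave all eight methyl ethers, and the route is rejoined at target 13.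

Step 7. Some of the six ethers may resist cleavage, and the catechol-rich octaphenol may be lost through air oxidation or irreversible adsorption during purification. The fallback sets out from 12. The crude product of the BBr3 reaction would be peracetylated directly (Ac2O, pyridine, DMAP) to octaacetate F4, which is non-polar, air-stable and separable on silica from under-demethylated material. Acid-catalysed methanolysis (HCl generated from AcCl in degassed MeOH, argon) would then release the phenols with only volatile co-products, and the route comes back at 13.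

Step 4. The potassium carboxylate ylide or the half-olefinated carboxylate may precipitate, which would stall the second olefination at the more hindered aldehyde next to the biaryl axis. The fallback sets out from 4 and uses an ester-masked ylide. Commercial methyl 8-bromooctanoate and PPh3 in refluxing MeCN would give (8-methoxy-8-oxooctyl)triphenylphosphonium bromide F5. NaN(SiMe3)2 in THF would convert it into the soluble ester ylide F6. Double olefination of 4 would give diene diester F7, hydrogenation over Pd/C the saturated diester F8, and saponification with LiOH in THF/H2O followed by acidification the diacid 9, where the route is rejoined.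

Further compounds
F1 | step 6 | 9,9'-(2',3',4,5-tetramethoxybiphenyl-2,5'-diyl)bis(N-methoxy-N-methylnonanamide) | CON(C)C(=O)CCCCCCCCc1cc(OC)c(OC)c(-c2cc(OC)c(OC)cc2CCCCCCCCC(=O)N(C)OC)c1
F2 | step 6 | 2,6-dimethoxyphenyllithium | [Li]c1c(OC)cccc1OC
F3 | step 6 | 9,9'-(2',3',4,5-tetramethoxybiphenyl-2,5'-diyl)bis[1-(2,6-dimethoxyphenyl)nonan-1-one] | COc1cccc(OC)c1C(=O)CCCCCCCCc1cc(OC)c(OC)c(-c2cc(OC)c(OC)cc2CCCCCCCCC(=O)c2c(OC)cccc2OC)c1
F4 | step 7 | 9,9'-(2',3',4,5-tetraacetoxybiphenyl-2,5'-diyl)bis[1-(2,6-diacetoxyphenyl)nonan-1-one] | O=C(CCCCCCCCc1cc(OC(C)=O)c(OC(C)=O)c(-c2cc(OC(C)=O)c(OC(C)=O)cc2CCCCCCCCC(=O)c2c(OC(C)=O)cccc2OC(C)=O)c1)c1c(OC(C)=O)cccc1OC(C)=O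
F5 | step 4 | (8-methoxy-8-oxooctyl)triphenylphosphonium bromide | COC(=O)CCCCCCC[P+](c1ccccc1)(c1ccccc1)c1ccccc1.[Br-]
F6 | step 4 | methyl 8-(triphenyl-λ5-phosphanylidene)octanoate | COC(=O)CCCCCCC=P(c1ccccc1)(c1ccccc1)c1ccccc1
F7 | step 4 | dimethyl 9,9'-(2',3',4,5-tetramethoxybiphenyl-2,5'-diyl)di(non-8-enoate), Z/E mixture | COC(=O)CCCCCCC=Cc1cc(OC)c(OC)c(-c2cc(OC)c(OC)cc2C=CCCCCCCC(=O)OC)c1
F8 | step 4 | dimethyl 9,9'-(2',3',4,5-tetramethoxybiphenyl-2,5'-diyl)dinonanoate | COC(=O)CCCCCCCCc1cc(OC)c(OC)c(-c2cc(OC)c(OC)cc2CCCCCCCCC(=O)OC)c1
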